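The bicyclic core is disconnected at C4–C5 and C9–C10, which unfolds rings A and B into an acyclic, enantiopure epoxy diene ketone made from (5E,9E)-farnesylacetone. Cp2TiCl opens the C3–C4 epoxide to a tertiary C4 radical. Two 6-endo closures build ring A and then ring B, and the tertiary C8 radical loses a C17 hydrogen to give the C8=C17 methylene. One operation sets C4, C5, C9, C10 and the exocyclic alkene. It exploits the methyl-branched carbons C4, C10 and C8 of rings A and B, each a stable tertiary radical site, and the C13 ketone, which halts the cascade. Olefination, C3 inversion and C18 oxidation follow.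

Key step: step 4

Numbering (labdane): ring A = C1–C5 and C10. Ring B = C5–C10. C17 = CH2 on C8, C18 = 4α (equatorial) carbon, C19 = 4β-CH3 (axial), C20 = 10β-CH3. The side chain C11–C16 sits on C9.

Assumption: commercial (5E,9E)-farnesylacetone is used as the single E,E isomer, because both alkene geometries are translated into C5, C9 and C10.

Step 1
Reactants: 1 (5E,9E)-farnesylacetone
Product: 2 (5E,9E,13E)-15-hydroxy-6,10,14-trimethylpentadeca-5,9,13-trien-2-one
Conditions: SeO2 (0.1 equiv), salicylic acid (0.1 equiv), t-BuOOH (3 equiv), CH2Cl2, 0 °C to rt, stopped at partial conversion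
Reagents that add atoms: tert-butyl hydroperoxide, CC(C)(C)OO
Why: Selenium dioxide allylic oxidation (ene reaction, then [2,3]-sigmatropic shift) should attack the terminal isopropylidene group fastest because it is the least hindered trisubstituted alkene, and it places the hydroxyl on the E methyl group while the saturated methyl ketone stays inert at this temperature.

Step 2
Reactants: 2 (5E,9E,13E)-15-hydroxy-6,10,14-trimethylpentadeca-5,9,13-trien-2-one
Product: 3 (5E,9E)-12-[(2S,3S)-3-(hydroxymethyl)-3-methyloxiran-2-yl]-6,10-dimethyldodeca-5,9-dien-2-one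
Conditions: Ti(OiPr)4 (0.1 equiv), L-(+)-diethyl tartrate (0.12 equiv), t-BuOOH (2 equiv, in decane), 4 Å molecular sieves, CH2Cl2, −20 °C
Reagents that add atoms: tert-butyl hydroperoxide, CC(C)(C)OO
Why: In the Sharpless asymmetric epoxidation only the alkene bearing the allylic hydroxyl is activated, and the L-(+)-tartrate catalyst should give the (2S,3S)-epoxide, so the future C3 is set as S and becomes the only source of absolute configuration.

Step 3
Reactants: 3 (5E,9E)-12-[(2S,3S)-3-(hydroxymethyl)-3-methyloxiran-2-yl]-6,10-dimethyldodeca-5,9-dien-2-one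
Product: 4 (5E,9E)-12-[(2S,3S)-3-(tert-butyldimethylsilyloxymethyl)-3-methyloxiran-2-yl]-6,10-dimethyldodeca-5,9-dien-2-one
Conditions: TBSCl, imidazole, CH2Cl2, 0 °C to rt
Reagents that add atoms: tert-butyldimethylsilyl chloride, CC(C)(C)[Si](C)(C)Cl
Why: Imidazole-promoted silylation of the primary alcohol is mild enough to avoid Payne rearrangement and removes the free hydroxyl that would otherwise bind titanium in step 4.

Step 4
Reactants: 4 (5E,9E)-12-[(2S,3S)-3-(tert-butyldimethylsilyloxymethyl)-3-methyloxiran-2-yl]-6,10-dimethyldodeca-5,9-dien-2-one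
Product: 6 3β-hydroxy-18-(tert-butyldimethylsilyloxy)-14,15-dinorlabd-8(17)-en-13-one, via titanium alkoxide 5 (not isolated)
Conditions: Cp2TiCl2 (2.5 equiv), Mn dust (8 equiv), THF (dry, degassed), rt, slow addition of 4; then 1 M aq. HCl
Reagents that add atoms: none
Why: Cp2TiCl, a single-electron donor of trivalent titanium, opens the epoxide homolytically at the more substituted C4–O bond (Nugent–RajanBabu opening) to the tertiary β-titanoxy C4 radical, which adds to C5 of the C5=C10 alkene, the new C10 radical adds to C9 of the C9=C8 alkene, and the tertiary C8 radical is captured by a second Cp2TiCl and loses a C17 hydrogen by β-hydride elimination, giving the exocyclic C8=C17 methylene under strictly anhydrous conditions. The closest known reaction type is the titanocene-mediated radical cyclization of epoxypolyprenes. Ring A closes 6-endo-trig (C4–C5) and ring B closes last, also 6-endo-trig (C10–C9), each mode being enforced by the methyl group on the inner alkene carbon, which makes the endo radical tertiary. C5, C10 and C9 follow from a chair–chair fold of the two E alkenes (5α-H and 10β-CH3 trans-fused, C9 chain equatorial), the face is chosen by the C3 stereocentre, whose bulky OTiCp2Cl group sits equatorial, and at the planar C4 radical the larger CH2OTBS group should take the equatorial 4α site to avoid 1,3-diaxial contact with the C10 methyl group. The cascade must stop after ring B, which the substrate secures because C13 is a saturated ketone carbon rather than an alkene carbon and aliphatic ketones are inert to Cp2TiCl, and the silyl ether must stay in place, which holds because tertiary radicals are trapped by titanium too slowly for β-elimination to compete with ring closure.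

Step 5
Reactants: 6 3β-hydroxy-18-(tert-butyldimethylsilyloxy)-14,15-dinorlabd-8(17)-en-13-one; 7 triethyl phosphonoacetate
Product: 8 ethyl (13E)-3β-hydroxy-18-(tert-butyldimethylsilyloxy)labda-8(17),13-dien-15-oate
Conditions: 7, NaH, THF, 0 °C (anion pre-formed); then 6, rt to 50 °C; chromatographic removal of the Z isomer
Reagents that add atoms: triethyl phosphonoacetate (7), CCOC(=O)CP(=O)(OCC)OCC
Why: The Horner–Wadsworth–Emmons reaction of the stabilised phosphonate anion with the unhindered C13 methyl ketone adds reversibly and should favour the E enoate (C12 trans to C15), while the hindered 3β-hydroxyl is not deprotonated by this weakly basic anion.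

Step 6
Reactants: 8 ethyl (13E)-3β-hydroxy-18-(tert-butyldimethylsilyloxy)labda-8(17),13-dien-15-oate
Product: 9 ethyl (13E)-3-oxo-18-(tert-butyldimethylsilyloxy)labda-8(17),13-dien-15-oate
Conditions: Dess–Martin periodinane, CH2Cl2, 0 °C to rt
Reagents that add atoms: none
Why: Dess–Martin oxidation converts the only free alcohol into the C3 ketone under near-neutral conditions that leave the silyl ether, the enoate and the exocyclic alkene untouched.

Step 7
Reactants: 9 ethyl (13E)-3-oxo-18-(tert-butyldimethylsilyloxy)labda-8(17),13-dien-15-oate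
Product: 11 (13E)-18-(tert-butyldimethylsilyloxy)labda-8(17),13-diene-3α,15-diol, via lithium alkoxide 10 (not isolated)
Conditions: LiBH(s-Bu)3 (L-Selectride), THF, −78 °C; then i-Bu2AlH (DIBAL-H), −78 to −20 °C; aq. potassium sodium tartrate
Reagents that add atoms: none
Why: The bulky tri-sec-butylborohydride cannot use the axial α trajectory, which is blocked by the axial hydrogens on C1 and C5, so it attacks C3 from the equatorial side and sets the axial 3α-alkoxide (substrate-controlled Selectride reduction of a cyclohexanone), after which i-Bu2AlH reduces the β,β-disubstituted enoate in 1,2 fashion to the allylic alcohol without changing the alkene geometry.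

Step 8
Reactants: 11 (13E)-18-(tert-butyldimethylsilyloxy)labda-8(17),13-diene-3α,15-diol
Product: 12 (13E)-3α,15-diacetoxy-18-(tert-butyldimethylsilyloxy)labda-8(17),13-diene
Conditions: Ac2O, 4-dimethylaminopyridine (cat.), pyridine, rt to 40 °C
Reagents that add atoms: acetic anhydride, CC(=O)OC(C)=O
Why: Nucleophilic catalysis by 4-dimethylaminopyridine is strong enough to acylate the hindered axial 3α-hydroxyl as well as the primary allylic one, and no stereocentre is touched.

Step 9
Reactants: 12 (13E)-3α,15-diacetoxy-18-(tert-butyldimethylsilyloxy)labda-8(17),13-diene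
Product: 13 (13E)-3α,15-diacetoxylabda-8(17),13-dien-18-ol
Conditions: HF·pyridine, pyridine, THF, 0 °C to rt
Reagents that add atoms: none
Why: Fluoride-driven Si–O cleavage under buffered, weakly acidic conditions frees the neopentyl C18 alcohol, keeps both acetates and disfavours base-induced acetyl migration from O3 to O18.

Step 10
Reactants: 13 (13E)-3α,15-diacetoxylabda-8(17),13-dien-18-ol
Product: 15 (13E)-3α,15-diacetoxylabda-8(17),13-dien-18-oic acid, via aldehyde 14 (not isolated)
Conditions: 1-methyl-2-azaadamantane N-oxyl (5 mol %), NaOCl (5 mol %), NaClO2, MeCN/aq. sodium phosphate buffer pH 6.8, rt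
Reagents that add atoms: sodium chlorite, [Na+].[O-]Cl=O
Why: The unhindered azaadamantane oxoammonium ion oxidises the neopentyl alcohol to the aldehyde, chlorite takes the aldehyde to the acid (Pinnick-type step), and the hypochlorite so formed re-oxidises the catalyst instead of attacking the alkenes, so the quaternary C4 is untouched.

Step 11
Reactants: 15 (13E)-3α,15-diacetoxylabda-8(17),13-dien-18-oic acid
Product: 16 (13E)-3α-acetoxy-15-hydroxylabda-8(17),13-dien-18-oic acid (target)
Conditions: K2CO3 (2 equiv), MeOH, 0 °C; then 1 M aq. HCl to pH 3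
Reagents that add atoms: none
Why: Base-catalysed transesterification (Zemplén-type methanolysis) is far faster at the unhindered primary allylic acetate than at the axial 3α-acetate next to the quaternary C4, whose neighbouring carboxylate also repels methoxide, so only O15 should be freed.

Compound list
1 | (5E,9E)-6,10,14-trimethylpentadeca-5,9,13-trien-2-one ((5E,9E)-farnesylacetone) | CC(C)=CCC/C(C)=C/CC/C(C)=C/CCC(C)=O | starting material
2 | (5E,9E,13E)-15-hydroxy-6,10,14-trimethylpentadeca-5,9,13-trien-2-one | OC/C(C)=C/CC/C(C)=C/CC/C(C)=C/CCC(C)=O | intermediate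
3 | (5E,9E)-12-[(2S,3S)-3-(hydroxymethyl)-3-methyloxiran-2-yl]-6,10-dimethyldodeca-5,9-dien-2-one | OC[C@]1(C)O[C@H]1CC/C(C)=C/CC/C(C)=C/CCC(C)=O | intermediate
4 | (5E,9E)-12-[(2S,3S)-3-(tert-butyldimethylsilyloxymethyl)-3-methyloxiran-2-yl]-6,10-dimethyldodeca-5,9-dien-2-one | CC(C)(C)[Si](C)(C)OC[C@]1(C)O[C@H]1CC/C(C)=C/CC/C(C)=C/CCC(C)=O | intermediate
5 | chlorobis(cyclopentadienyl)titanium 3β-alkoxide of 6 (tetravalent titanium, Cp drawn σ-bonded) | C=C1CC[C@@H]2[C@](C)(CC[C@H](O[Ti](Cl)(C3C=CC=C3)C3C=CC=C3)[C@@]2(C)CO[Si](C)(C)C(C)(C)C)[C@H]1CCC(C)=O | intermediate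
6 | 3β-hydroxy-18-(tert-butyldimethylsilyloxy)-14,15-dinorlabd-8(17)-en-13-one (trans-decalin; 3β-OH equatorial, 4α-CH2OTBS equatorial, 4β-CH3, 5α-H, 9α-H, 10β-CH3) | C=C1CC[C@@H]2[C@](C)(CC[C@H](O)[C@@]2(C)CO[Si](C)(C)C(C)(C)C)[C@H]1CCC(C)=O | intermediate
7 | triethyl phosphonoacetate | CCOC(=O)CP(=O)(OCC)OCC | starting material
8 | ethyl (13E)-3β-hydroxy-18-(tert-butyldimethylsilyloxy)labda-8(17),13-dien-15-oate | C=C1CC[C@@H]2[C@](C)(CC[C@H](O)[C@@]2(C)CO[Si](C)(C)C(C)(C)C)[C@H]1CC/C(C)=C/C(=O)OCC | intermediate
9 | ethyl (13E)-3-oxo-18-(tert-butyldimethylsilyloxy)labda-8(17),13-dien-15-oate | C=C1CC[C@@H]2[C@](C)(CCC(=O)[C@@]2(C)CO[Si](C)(C)C(C)(C)C)[C@H]1CC/C(C)=C/C(=O)OCC | intermediate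
10 | lithium 3α-alkoxide of ethyl (13E)-3α-hydroxy-18-(tert-butyldimethylsilyloxy)labda-8(17),13-dien-15-oate | C=C1CC[C@@H]2[C@](C)(CC[C@@H]([O-])[C@@]2(C)CO[Si](C)(C)C(C)(C)C)[C@H]1CC/C(C)=C/C(=O)OCC.[Li+] | intermediate
11 | (13E)-18-(tert-butyldimethylsilyloxy)labda-8(17),13-diene-3α,15-diol (3α-OH axial) | C=C1CC[C@@H]2[C@](C)(CC[C@@H](O)[C@@]2(C)CO[Si](C)(C)C(C)(C)C)[C@H]1CC/C(C)=C/CO | intermediate
12 | (13E)-3α,15-diacetoxy-18-(tert-butyldimethylsilyloxy)labda-8(17),13-diene | C=C1CC[C@@H]2[C@](C)(CC[C@@H](OC(C)=O)[C@@]2(C)CO[Si](C)(C)C(C)(C)C)[C@H]1CC/C(C)=C/COC(C)=O | intermediate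
13 | (13E)-3α,15-diacetoxylabda-8(17),13-dien-18-ol | C=C1CC[C@@H]2[C@](C)(CC[C@@H](OC(C)=O)[C@@]2(C)CO)[C@H]1CC/C(C)=C/COC(C)=O | intermediate
14 | (13E)-3α,15-diacetoxylabda-8(17),13-dien-18-al | C=C1CC[C@@H]2[C@](C)(CC[C@@H](OC(C)=O)[C@@]2(C)C=O)[C@H]1CC/C(C)=C/COC(C)=O | intermediate
15 | (13E)-3α,15-diacetoxylabda-8(17),13-dien-18-oic acid | C=C1CC[C@@H]2[C@](C)(CC[C@@H](OC(C)=O)[C@@]2(C)C(=O)O)[C@H]1CC/C(C)=C/COC(C)=O | intermediate
16 | (3R,4S,5R,9S,10R,13E)-3α-acetoxy-15-hydroxylabda-8(17),13-dien-18-oic acid | C=C1CC[C@@H]2[C@](C)(CC[C@@H](OC(C)=O)[C@@]2(C)C(=O)O)[C@H]1CC/C(C)=C/CO | target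

Total step count: 11. Longest linear sequence: 11 steps (from 1).

Steps most likely to fail

Risk 1 (step 4). Three processes may intrude: loss of stereocontrol at the planar C4 radical, hydrogen capture or termination after ring A only, and deoxygenation of the epoxide. The fallback sets out from 4 and returns at 8, and it replaces the radical cascade with a polar, stereospecific one.
- Compound 4 is first olefinated with 7 (NaH, THF) to the acyclic ethyl (2E,6E,10E)-13-[(2S,3S)-3-(tert-butyldimethylsilyloxymethyl)-3-methyloxiran-2-yl]-3,7,11-trimethyltrideca-2,6,10-trienoate F1.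
- F1 is then treated with MeAlCl2 in CH2Cl2 at −78 °C.
- C5 attacks C4 anti to the departing oxygen, so the E-derived CH2OTBS group is carried stereospecifically into the 4α position.
- The electron-poor enoate alkene cannot join the cationic cascade.
- Proton loss from C17 of the C8 cation leads to 8, after separation from endocyclic alkene isomers.

Risk 2 (step 7). Facial selectivity of hydride delivery at C3 may be poor, or the enoate may undergo conjugate reduction. The fallback sets out from 9 and returns at 11, and it replaces substrate control with catalyst control.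
- A Corey–Bakshi–Shibata reduction is run with (S)-1-methyl-3,3-diphenyltetrahydropyrrolo[1,2-c][1,3,2]oxazaborole ((S)-Me-CBS) and catecholborane in toluene at −78 °C.
- The catalyst distinguishes the quaternary C4 flank from the C2 methylene, and catecholborane leaves the alkenes alone.
- This should give ethyl (13E)-3α-hydroxy-18-(tert-butyldimethylsilyloxy)labda-8(17),13-dien-15-oate F2.
- F2 is isolated, purified from any 3β epimer and reduced with i-Bu2AlH to 11.

Risk 3 (step 9). Once O18 is free, the acetyl group may migrate from the hindered O3 to the primary O18 through a six-membered orthoester. The fallback sets out from 11 and returns at 15. It changes the order of events so that no C3 acetate is present while O18 is free.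
- Selective acetylation of the primary allylic hydroxyl (Ac2O, 1 equiv, pyridine, 0 °C) gives (13E)-15-acetoxy-18-(tert-butyldimethylsilyloxy)labda-8(17),13-dien-3α-ol F3.
- HF·pyridine gives (13E)-15-acetoxylabda-8(17),13-diene-3α,18-diol F4.
- 2,2,6,6-Tetramethylpiperidine N-oxyl (TEMPO) with PhI(OAc)2 oxidises only the primary C18 hydroxyl, giving (13E)-15-acetoxy-3α-hydroxylabda-8(17),13-dien-18-al F5.
- NaClO2/NaH2PO4/2-methyl-2-butene (Pinnick oxidation) gives (13E)-15-acetoxy-3α-hydroxylabda-8(17),13-dien-18-oic acid F6.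
- Ac2O/4-dimethylaminopyridine/pyridine, with aqueous hydrolysis of the mixed anhydride, gives 15.

Further compounds
F1 | step 4 | ethyl (2E,6E,10E)-13-[(2S,3S)-3-(tert-butyldimethylsilyloxymethyl)-3-methyloxiran-2-yl]-3,7,11-trimethyltrideca-2,6,10-trienoate | CC(C)(C)[Si](C)(C)OC[C@]1(C)O[C@H]1CC/C(C)=C/CC/C(C)=C/CC/C(C)=C/C(=O)OCC
F2 | step 7 | ethyl (13E)-3α-hydroxy-18-(tert-butyldimethylsilyloxy)labda-8(17),13-dien-15-oate | C=C1CC[C@@H]2[C@](C)(CC[C@@H](O)[C@@]2(C)CO[Si](C)(C)C(C)(C)C)[C@H]1CC/C(C)=C/C(=O)OCC
F3 | step 9 | (13E)-15-acetoxy-18-(tert-butyldimethylsilyloxy)labda-8(17),13-dien-3α-ol | C=C1CC[C@@H]2[C@](C)(CC[C@@H](O)[C@@]2(C)CO[Si](C)(C)C(C)(C)C)[C@H]1CC/C(C)=C/COC(C)=O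
F4 | step 9 | (13E)-15-acetoxylabda-8(17),13-diene-3α,18-diol | C=C1CC[C@@H]2[C@](C)(CC[C@@H](O)[C@@]2(C)CO)[C@H]1CC/C(C)=C/COC(C)=O
F5 | step 9 | (13E)-15-acetoxy-3α-hydroxylabda-8(17),13-dien-18-al | C=C1CC[C@@H]2[C@](C)(CC[C@@H](O)[C@@]2(C)C=O)[C@H]1CC/C(C)=C/COC(C)=O
F6 | step 9 | (13E)-15-acetoxy-3α-hydroxylabda-8(17),13-dien-18-oic acid | C=C1CC[C@@H]2[C@](C)(CC[C@@H](O)[C@@]2(C)C(=O)O)[C@H]1CC/C(C)=C/COC(C)=O
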